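**Retrosynthetic overview**
- The target is 15-acetoxy-ent-labd-8(17)-en-19-oic acid (13R). The one strategic cut is C11–C12, between two primary carbons, closed by an electrochemical, nickel-catalysed doubly decarboxylative coupling.
- Left half: a tetranor 12,19-diacid that carries C4, C5, C9, C10 and the 8(17)-alkene, all taken from andrographolide (cut at C12=C13, remove 3-OH, oxidise C19).
- Right half: (S)-5-acetoxy-3-methylpentanoic acid, with C13 taken from methyl hydrogen (R)-3-methylglutarate by telling its two ends apart.
- Ring order: no ring is built; the trans-fused rings A and B are bought intact and only re-functionalised.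

Assumption: andrographolide and methyl hydrogen (R)-3-methylglutarate are taken as cheap, enantiopure commercial materials; positions are given in ent-labdane numbering (C1–C20).

**Step 1**
Reactants: 1 andrographolide
Product: 2 2-[(1R,4aS,5R,6R,8aS)-6-hydroxy-5-(hydroxymethyl)-5,8a-dimethyl-2-methylidenedecahydronaphthalen-1-yl]acetaldehyde
Conditions: KMnO4 (1.4 equiv, portionwise), THF–H2O (10:1), 0 °C, 1 h
Reagents that add atoms: potassium permanganate, [K+].[O-][Mn](=O)(=O)=O
Why: Permanganate oxidative cleavage (cyclic manganate ester, then C–C scission) is expected to be fastest at the electron-poor, conjugated C12=C13 alkylidene-lactone bond, so with limiting oxidant at 0 °C the isolated 8(17)-methylidene should survive; no stereocentre is touched.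

**Step 2**
Reactants: 2 2-[(1R,4aS,5R,6R,8aS)-6-hydroxy-5-(hydroxymethyl)-5,8a-dimethyl-2-methylidenedecahydronaphthalen-1-yl]acetaldehyde
Product: 3 3,19-O-thiocarbonyl derivative of 2 (six-membered cyclic thionocarbonate bridging O3 and O19)
Conditions: 1,1′-thiocarbonyldiimidazole (1.2 equiv), DMAP (10 mol %), THF, 23 → 50 °C
Reagents that add atoms: 1,1′-thiocarbonyldiimidazole, S=C(n1ccnc1)n1ccnc1
Why: Thiocarbonylation of a 1,3-diol: the primary C19–OH is acylated first and the neighbouring equatorial C3–OH closes the cis-fused 1,3-dioxane-2-thione (same geometry as the well-known 3,19-acetonide of andrographolide); the aldehyde is inert and no stereocentre changes.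

**Step 3**
Reactants: 3 3,19-O-thiocarbonyl derivative of 2
Product: 5 2-[(1R,4aS,5R,8aS)-5-(hydroxymethyl)-5,8a-dimethyl-2-methylidenedecahydronaphthalen-1-yl]acetaldehyde, via stannyl thiocarbonate 4 (not isolated)
Conditions: Bu3SnH (1.5 equiv, slow addition), AIBN (0.1 equiv), toluene, 100 °C; then 1 M NaOH, THF, 0 °C, 20 min
Reagents that add atoms: none
Why: Barton–McCombie-type radical deoxygenation of a cyclic thionocarbonate: Bu3Sn• adds to C=S, the adduct fragments at the secondary C3–O bond (secondary radical favoured over the neopentyl primary C19 radical), Bu3SnH quenches the C3 radical and base hydrolyses the S-stannyl thiocarbonate to the C19 alcohol; C3 ceases to be a stereocentre and the others are untouched.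

**Step 4**
Reactants: 5 2-[(1R,4aS,5R,8aS)-5-(hydroxymethyl)-5,8a-dimethyl-2-methylidenedecahydronaphthalen-1-yl]acetaldehyde
Product: 6 (1R,4aS,5R,8aS)-5-(carboxymethyl)-1,4a-dimethyl-6-methylidenedecahydronaphthalene-1-carboxylic acid
Conditions: CrO3, H2SO4, H2O, acetone, 0 → 23 °C, 2 h (kept short and cold)
Reagents that add atoms: water, O (both new oxygen atoms enter through the aldehyde hydrates); chromium trioxide, O=[Cr](=O)=O (as H2CrO4, whose oxygen atoms exchange with water)
Why: Chromic acid (Jones) oxidation takes the C12 aldehyde and the neopentyl C19 primary alcohol to carboxylic acids through their hydrates, while the 1,1-disubstituted alkene is inert to hexavalent chromium under these conditions; no stereocentre is touched.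

**Step 5**
Reactants: 7 methyl hydrogen (R)-3-methylglutarate [(3R)-5-methoxy-3-methyl-5-oxopentanoic acid]
Product: 9 (4S)-4-methyloxan-2-one, via hydroxy acid 8 (not isolated)
Conditions: LiBH4 (2.5 equiv), THF, 0 → 45 °C; then 2 M HCl, 23 °C; distillation
Reagents that add atoms: none
Why: Chemoselective hydride reduction: LiBH4 reduces the methyl ester but not the lithium carboxylate, and acidification lactonises the hydroxy acid, so the two ends of the glutarate are differentiated while the bought stereocentre (future C13) is untouched (its descriptor changes from R to S by priority only).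

**Step 6**
Reactants: 9 (4S)-4-methyloxan-2-one
Product: 11 (3S)-5-acetoxy-3-methylpentanoic acid, via sodium hydroxy carboxylate 10 (not isolated)
Conditions: NaOH (1.0 equiv), H2O–MeOH, 23 °C, evaporate to dryness; Ac2O (3 equiv), pyridine, DMAP (5 mol %), 0 → 23 °C; then H2O, 1 M HCl
Reagents that add atoms: sodium hydroxide, [Na+].[OH-]; acetic anhydride, CC(=O)OC(C)=O
Why: Lactone saponification followed by DMAP-catalysed O-acetylation of the alcohol of the carboxylate salt (fast O-acylation outruns relactonisation and any mixed anhydride is hydrolysed on aqueous work-up); the stereocentre is not involved.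

**Step 7**
Reactants: 6 (1R,4aS,5R,8aS)-5-(carboxymethyl)-1,4a-dimethyl-6-methylidenedecahydronaphthalene-1-carboxylic acid; 11 (3S)-5-acetoxy-3-methylpentanoic acid (3 equiv)
Product: 14 15-acetoxy-ent-labd-8(17)-en-19-oic acid (13R; target), via decalin NHPI ester 12 (not isolated), via side-chain NHPI ester 13 (not isolated)
Conditions: N-hydroxyphthalimide (4.2 equiv), N,N′-diisopropylcarbodiimide (4.0 equiv), DMAP (5 mol %), DMF, 0 → 23 °C, 3 h; then NiCl2·6H2O (20 mol %), 2,2′:6′,2″-terpyridine (20 mol %), AgNO3 (30 mol %), undivided cell, Mg anode, reticulated vitreous carbon cathode, constant current 12 mA (about 3 F per mol of ester), 23 °C, Ar; 1 M HCl work-up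
Reagents that add atoms: none
Why: Proposed new method: a one-pot, site-selective doubly decarboxylative C(sp3)–C(sp3) cross-coupling on a substrate that keeps a free carboxylic acid — carbodiimide/N-hydroxyphthalimide activation is gated by sterics (the C19 carboxyl, axial on quaternary C4 and flanked by the syn-axial C20 methyl, should not form an active ester at 23 °C, whereas the two CH2–CO2H groups do), the cathode and low-valent terpyridine-ligated nickel then reduce both N-acyloxyphthalimides by single-electron transfer to the primary C11 and C12 radicals, which are captured one after the other by nickel and joined by reductive elimination from trivalent nickel, the 3:1 excess of 13 steering 12 into the cross product, while the C19 acid only becomes a magnesium carboxylate that is not reduced at the cathode and cannot be oxidised at the sacrificial Mg anode, and the 8(17)-alkene should survive because nickel capture of the homoallylic C11 radical is expected to outrun its slow 3-exo closure; closest known reaction type: nickel-electrocatalytic doubly decarboxylative coupling of two preformed alkyl N-hydroxyphthalimide esters (a reductive radical cross-coupling, the cathodic counterpart of a mixed Kolbe coupling); no stereocentre is formed, and C9 and C13 (each β to a radical carbon) keep their configuration.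

**Compound list**
1 | andrographolide | C[C@@]12CC[C@H]([C@@]([C@H]1CCC(=C)[C@H]2C/C=C/3\[C@@H](COC3=O)O)(C)CO)O | starting material
2 | 2-[(1R,4aS,5R,6R,8aS)-6-hydroxy-5-(hydroxymethyl)-5,8a-dimethyl-2-methylidenedecahydronaphthalen-1-yl]acetaldehyde | C[C@@]12CC[C@H]([C@@]([C@H]1CCC(=C)[C@H]2CC=O)(C)CO)O | intermediate
3 | 3,19-O-thiocarbonyl derivative of 2 (cyclic thionocarbonate) | C[C@@]12CC[C@H]([C@@]([C@H]1CCC(=C)[C@H]2CC=O)(C)CO3)OC3=S | intermediate
4 | 3-deoxy aldehyde carrying C19–O–C(=O)–S–SnBu3 (O-alkyl S-tributylstannyl thiocarbonate) | C[C@@]12CCC[C@@]([C@H]1CCC(=C)[C@H]2CC=O)(C)COC(=O)S[Sn](CCCC)(CCCC)CCCC | intermediate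
5 | 2-[(1R,4aS,5R,8aS)-5-(hydroxymethyl)-5,8a-dimethyl-2-methylidenedecahydronaphthalen-1-yl]acetaldehyde | C[C@@]12CCC[C@@]([C@H]1CCC(=C)[C@H]2CC=O)(C)CO | intermediate
6 | (1R,4aS,5R,8aS)-5-(carboxymethyl)-1,4a-dimethyl-6-methylidenedecahydronaphthalene-1-carboxylic acid | C[C@@]12CCC[C@@]([C@H]1CCC(=C)[C@H]2CC(=O)O)(C)C(=O)O | intermediate
7 | methyl hydrogen (R)-3-methylglutarate | OC(=O)C[C@@H](C)CC(=O)OC | starting material
8 | (3S)-5-hydroxy-3-methylpentanoic acid | OC(=O)C[C@@H](C)CCO | intermediate
9 | (4S)-4-methyloxan-2-one | O=C1C[C@@H](C)CCO1 | intermediate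
10 | sodium (3S)-5-hydroxy-3-methylpentanoate | [Na+].[O-]C(=O)C[C@@H](C)CCO | intermediate
11 | (3S)-5-acetoxy-3-methylpentanoic acid | OC(=O)C[C@@H](C)CCOC(C)=O | intermediate
12 | C12 N-hydroxyphthalimide ester of 6 (C19 acid free) | C[C@@]12CCC[C@@]([C@H]1CCC(=C)[C@H]2CC(=O)ON3C(=O)c4ccccc4C3=O)(C)C(=O)O | intermediate
13 | N-hydroxyphthalimide ester of 11 | O=C(C[C@@H](C)CCOC(C)=O)ON1C(=O)c2ccccc2C1=O | intermediate
14 | (1R,4aS,5R,8aS)-5-[(3R)-5-acetoxy-3-methylpentyl]-1,4a-dimethyl-6-methylidenedecahydronaphthalene-1-carboxylic acid | C=C1CC[C@H]2[C@@](C)(CCC[C@@]2(C)C(=O)O)[C@@H]1CC[C@@H](C)CCOC(C)=O | target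

**Totals**
Total step count: 7. Longest linear sequence: 5 (steps 1, 2, 3, 4, 7).

**Three steps most likely to fail**

Step 7 (the proposed new coupling). Risks are partial activation of the C19 acid, homodimer formation, and reduction of the radicals to C–H. The fallback uses known chemistry, sets out from 5 and comes back at 14. NaClO2, NaH2PO4 and 2-methyl-2-butene in t-BuOH–H2O oxidise only the aldehyde of 5 to give the hydroxy acid F1. A classical mixed Kolbe electrolysis of F1 with 11 (5 equiv) at Pt electrodes in MeOH, 10 % neutralised with KOH, at high current density and 30–40 °C, couples the two anodically formed primary radicals to the 19-alcohol F2; the neopentyl alcohol and the acetate are inert there. CrO3/H2SO4 in acetone at 0 °C then oxidises F2 to 14.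

Step 3 (regioselective radical deoxygenation with an aldehyde present). Risks are fragmentation toward C19, tin hydride reduction of the aldehyde, and aldol loss during the basic hydrolysis. The fallback sets out from 2 and comes back at 5. TBSCl and imidazole in DMF at 0 °C silylate only the primary C19–OH to give the silyl ether F3. PhOC(S)Cl with DMAP and pyridine in CH2Cl2 converts the C3–OH into the phenyl thionocarbonate F4. Bu3SnH/AIBN in toluene at 90 °C gives the 3-deoxy silyl ether F5, in which only one C–O bond can break. Aqueous HF in MeCN at 0 °C frees the alcohol and gives 5.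

Step 1 (chemoselective cleavage of C12=C13 beside the 8(17)-alkene). Risks are attack on the methylidene and over-oxidation of the aldehyde. The fallback sets out from 1 and comes back at 2. mCPBA in CH2Cl2 at 0 °C epoxidises only the electron-rich 8(17)-alkene, from the face away from the C20 methyl, to give the 8,17-epoxide F6. With the conjugated alkene now the only C=C, O3 in CH2Cl2–MeOH at −78 °C followed by Me2S cleaves C12=C13 to the epoxy aldehyde F7. Zn dust, NaI and NaOAc in AcOH (iodohydrin, then reductive elimination) restore the 8(17)-alkene and give 2.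

**Further compounds**
F1 | step 7 | 2-[(1R,4aS,5R,8aS)-5-(hydroxymethyl)-5,8a-dimethyl-2-methylidenedecahydronaphthalen-1-yl]acetic acid | C[C@@]12CCC[C@@]([C@H]1CCC(=C)[C@H]2CC(=O)O)(C)CO
F2 | step 7 | (3R)-5-[(1R,4aS,5R,8aS)-5-(hydroxymethyl)-5,8a-dimethyl-2-methylidenedecahydronaphthalen-1-yl]-3-methylpentyl acetate (15-acetoxy-ent-labd-8(17)-en-19-ol) | C[C@@]12CCC[C@@]([C@H]1CCC(=C)[C@H]2CC[C@@H](C)CCOC(C)=O)(C)CO
F3 | step 3 | 19-O-tert-butyldimethylsilyl ether of 2 | C[C@@]12CC[C@H]([C@@]([C@H]1CCC(=C)[C@H]2CC=O)(C)CO[Si](C)(C)C(C)(C)C)O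
F4 | step 3 | 3-O-(phenoxythiocarbonyl) derivative of F3 | C[C@@]12CC[C@H]([C@@]([C@H]1CCC(=C)[C@H]2CC=O)(C)CO[Si](C)(C)C(C)(C)C)OC(=S)Oc3ccccc3
F5 | step 3 | 19-O-tert-butyldimethylsilyl ether of 5 | C[C@@]12CCC[C@@]([C@H]1CCC(=C)[C@H]2CC=O)(C)CO[Si](C)(C)C(C)(C)C
F6 | step 1 | 8,17-epoxide of andrographolide (spiro-oxirane at C8, oxygen on the face opposite the C20 methyl) | C[C@@]12CC[C@H]([C@@]([C@H]1CC[C@@]3(CO3)[C@H]2C/C=C/4\[C@@H](COC4=O)O)(C)CO)O
F7 | step 1 | 8,17-epoxide of aldehyde 2 | C[C@@]12CC[C@H]([C@@]([C@H]1CC[C@@]3(CO3)[C@H]2CC=O)(C)CO)O
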